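**Retrosynthetic overview**

1. Hanultarin ⇒ (global O-desilylation) its tri-TBS ether ⇒ (ester C–O) the C2-symmetric (2R,3R)-diol (bis-O-TBS secoisolariciresinol) + 4-O-TBS-ferulic acid. The two CH2OH groups are homotopic, so mono-acylation needs no regiocontrol.
2. Diol ⇒ (reductive removal of two oxazolidinone auxiliaries) the (2R,3R)-2,3-dibenzylsuccinyl bis-imide.
3. Key disconnection: the central C2–C3 bond (lignan C8–C8′) between two carbonyl α-carbons ⇒ one enolate plus one enolonium equivalent of the same imide. Both stereocenters are set in this single oxidative homocoupling by the (S)-4-benzyloxazolidinone.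
4. The enolate is made by conjugate hydride addition to the N-feruloyl imide, not by deprotonation, so one protected ferulic acid supplies both halves of the core and the ester side chain (all 30 skeletal carbons).
5. Rings: none is formed. The three arenes come from ferulic acid; the oxazolidinone ring is bought and recovered.

Assumption: compounds are numbered in the order of first appearance in the forward steps (the overview uses names only); commercial ferulic acid is the E isomer.

**Route**

Step 1
Reactants: 1 (E)-ferulic acid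
Product: 3 (E)-3-[4-(tert-butyldimethylsilyloxy)-3-methoxyphenyl]acrylic acid (4-O-TBS-ferulic acid), via bis-TBS ferulate 2 (not isolated)
Conditions: TBSCl (2.3 equiv), imidazole (5 equiv), DMF, rt; then AcOH/THF/H2O (3:1:1), rt
Reagents that add atoms: tert-butyldimethylsilyl chloride (TBSCl), CC(C)(C)[Si](C)(C)Cl
Why: Silylation of phenol and acid followed by selective hydrolysis of the far more labile silyl ester (aryl silyl ethers survive aqueous AcOH); no stereocenter is involved and the E-alkene is untouched.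

Step 2
Reactants: 3 4-O-TBS-ferulic acid; 4 (S)-4-benzyl-2-oxazolidinone
Product: 6 (S)-4-benzyl-3-{(E)-3-[4-(tert-butyldimethylsilyloxy)-3-methoxyphenyl]acryloyl}oxazolidin-2-one, via mixed pivalic anhydride 5 (not isolated)
Conditions: PivCl, Et3N, THF, −20 °C; then 4, LiCl, −20 °C → rt
Reagents that add atoms: none
Why: Mixed-anhydride N-acylation of an oxazolidinone under LiCl/Et3N activation, with attack at the less hindered cinnamoyl carbonyl; the auxiliary stereocenter is not touched.

Step 3
Reactants: 6 N-feruloyl imide (two molecules)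
Product: 9 (2R,3R)-1,4-bis[(S)-4-benzyl-2-oxooxazolidin-3-yl]-2,3-bis[4-(tert-butyldimethylsilyloxy)-3-methoxybenzyl]butane-1,4-dione, via lithium Z-enolate 7 (not isolated), via trivalent-iodine enolonium equivalent 8 (not isolated)
Conditions: LiBH(s-Bu)3 (1.0 equiv), THF, −78 °C (6 added slowly to the hydride); then PhI(OAc)2 (0.55 equiv), THF, −78 → 0 °C
Reagents that add atoms: none
Why: Proposed new method: conjugate hydride addition to the lithium-chelated s-cis N-enoyl imide gives the Z-enolate 7 with s-Bu3B as a spectator (closest known type: LiBH(s-Bu)3 reductive aldol and reductive alkylation of chiral enoyl imides and sultams); PhI(OAc)2 then turns half of 7 into the O-bound trivalent-iodine enolate 8, whose α-carbon is now electrophilic, and a second molecule of 7 attacks that carbon with loss of PhI (closest known type: oxidative homocoupling of preformed lithium enolates of chiral 3-(3-arylpropanoyl)oxazolidinones with PhI(OAc)2, CuCl2 or TiCl4); each α-carbon bonds on the face opposite the C4 benzyl group of its own (S)-auxiliary, the same facial sense as Evans alkylation, which sets both new stereocenters as R, and the minor R,S isomer is a diastereomer removable by chromatography or crystallisation.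

Step 4
Reactants: 9 (R,R)-bis-imide
Product: 10 (2R,3R)-2,3-bis[4-(tert-butyldimethylsilyloxy)-3-methoxybenzyl]butane-1,4-diol
Conditions: LiBH4 (5 equiv), H2O (2.2 equiv), Et2O/THF, 0 °C → rt; aq. NH4Cl work-up
Reagents that add atoms: none
Why: Reductive cleavage of N-acyl oxazolidinones by LiBH4/H2O at the exocyclic carbonyl (a lactone formed by attack of the first alkoxide on the second imide is reduced on to the same diol); the conditions are non-epimerising, the R,R centers are retained, and auxiliary 4 is recovered.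

Step 5
Reactants: 10 (R,R)-diol (2 equiv, excess recovered); 3 4-O-TBS-ferulic acid (1 equiv)
Product: 11 (2R,3R)-2,3-bis[4-(tert-butyldimethylsilyloxy)-3-methoxybenzyl]-4-hydroxybutyl (E)-3-[4-(tert-butyldimethylsilyloxy)-3-methoxyphenyl]acrylate (tri-O-TBS hanultarin)
Conditions: EDC·HCl, DMAP (cat.), CH2Cl2, 0 °C → rt; 3 added slowly
Reagents that add atoms: none
Why: Steglich esterification; the two hydroxyls are homotopic so only one mono-ester exists (acyl migration is degenerate), excess diol suppresses the diester, and no stereocenter is touched.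

Step 6
Reactants: 11 tri-O-TBS hanultarin
Product: 12 hanultarin, (2R,3R)-4-hydroxy-2,3-bis(4-hydroxy-3-methoxybenzyl)butyl (E)-3-(4-hydroxy-3-methoxyphenyl)acrylate
Conditions: Bu4NF (3.3 equiv), AcOH (3.5 equiv), THF, 0 °C
Reagents that add atoms: none
Why: Fluoride-mediated cleavage of three aryl silyl ethers, buffered with AcOH so that no free phenoxide attacks the cinnamate ester; the alkene geometry and both stereocenters are unaffected.

**Compound list**

1 | (E)-ferulic acid | COc1cc(/C=C/C(=O)O)ccc1O | starting material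
2 | tert-butyldimethylsilyl (E)-3-[4-(tert-butyldimethylsilyloxy)-3-methoxyphenyl]acrylate (formed in the flask) | COc1cc(/C=C/C(=O)O[Si](C)(C)C(C)(C)C)ccc1O[Si](C)(C)C(C)(C)C | intermediate
3 | (E)-3-[4-(tert-butyldimethylsilyloxy)-3-methoxyphenyl]acrylic acid | COc1cc(/C=C/C(=O)O)ccc1O[Si](C)(C)C(C)(C)C | intermediate
4 | (S)-4-benzyl-2-oxazolidinone | O=C1N[C@@H](Cc2ccccc2)CO1 | starting material
5 | mixed anhydride of 3 and pivalic acid (formed in the flask) | COc1cc(/C=C/C(=O)OC(=O)C(C)(C)C)ccc1O[Si](C)(C)C(C)(C)C | intermediate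
6 | (S)-4-benzyl-3-{(E)-3-[4-(tert-butyldimethylsilyloxy)-3-methoxyphenyl]acryloyl}oxazolidin-2-one | COc1cc(/C=C/C(=O)N2C(=O)OC[C@@H]2Cc2ccccc2)ccc1O[Si](C)(C)C(C)(C)C | intermediate
7 | lithium Z-enolate of the saturated imide (formed in the flask) | [Li]O/C(=C\Cc1ccc(O[Si](C)(C)C(C)(C)C)c(OC)c1)N1C(=O)OC[C@@H]1Cc1ccccc1 | intermediate
8 | O-[acetoxy(phenyl)iodanyl] Z-enol ether of the same imide, the enolonium equivalent (formed in the flask) | CC(=O)O[I](c1ccccc1)O/C(=C\Cc1ccc(O[Si](C)(C)C(C)(C)C)c(OC)c1)N1C(=O)OC[C@@H]1Cc1ccccc1 | intermediate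
9 | (2R,3R)-1,4-bis[(S)-4-benzyl-2-oxooxazolidin-3-yl]-2,3-bis[4-(tert-butyldimethylsilyloxy)-3-methoxybenzyl]butane-1,4-dione | O=C(N1C(=O)OC[C@@H]1Cc1ccccc1)[C@H](Cc1ccc(O[Si](C)(C)C(C)(C)C)c(OC)c1)[C@@H](Cc1ccc(O[Si](C)(C)C(C)(C)C)c(OC)c1)C(=O)N1C(=O)OC[C@@H]1Cc1ccccc1 | intermediate
10 | (2R,3R)-2,3-bis[4-(tert-butyldimethylsilyloxy)-3-methoxybenzyl]butane-1,4-diol | OC[C@H](Cc1ccc(O[Si](C)(C)C(C)(C)C)c(OC)c1)[C@H](CO)Cc1ccc(O[Si](C)(C)C(C)(C)C)c(OC)c1 | intermediate
11 | tri-O-TBS hanultarin | COc1cc(/C=C/C(=O)OC[C@H](Cc2ccc(O[Si](C)(C)C(C)(C)C)c(OC)c2)[C@H](CO)Cc2ccc(O[Si](C)(C)C(C)(C)C)c(OC)c2)ccc1O[Si](C)(C)C(C)(C)C | intermediate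
12 | hanultarin | COc1cc(/C=C/C(=O)OC[C@H](Cc2ccc(O)c(OC)c2)[C@H](CO)Cc2ccc(O)c(OC)c2)ccc1O | target

**Step count**

Total steps: 6. Longest linear sequence: 6 (steps 1 to 6; compound 3 from step 1 is used again in step 5).

**Steps most likely to fail, with fallbacks**

Step 3 (highest risk). Possible failures are 1,2-reduction of the imide, Michael addition of 7 to unreacted 6, or interference of s-Bu3B with the iodine oxidant. The fallback sets out from 6 and comes back at 9. Hydrogenate the alkene (H2, 10% Pd/C, EtOAc) to the saturated imide F1. Deprotonate it with LiN(i-Pr)2 (THF, −78 °C) to the borane-free lithium enolate 7. Transmetalate with TiCl4 to the trichlorotitanium enolate F2. Homolysis of its Ti–O bond (tetravalent to trivalent titanium) gives auxiliary-bearing α-carbonyl radicals that dimerise to 9. This replaces hydride addition and the two-electron iodine pathway by deprotonation and a one-electron coupling.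

Step 4. The bis-imide is hindered, so hydride may be slow or open the oxazolidinone ring. The fallback sets out from 9 and comes back at 10. Transthioesterify with LiSEt (from EtSH and n-BuLi, THF, 0 °C), which attacks only the exocyclic carbonyls even of hindered imides. This gives the bis(S-ethyl thioester) F3 and returns auxiliary 4. The unhindered thioesters are then reduced with LiBH4 (THF, 0 °C) to 10.

Step 5. Mono- versus bis-acylation of a symmetric diol is statistical and may give a poor yield of 11. The fallback sets out from 10 and 3 and comes back at 11. Heat 10 with Bu2SnO (toluene, reflux, water removed) to the dibutylstannylene acetal F4. Convert 3 into the acid chloride F5 with (COCl)2 and cat. DMF in CH2Cl2. Add F5 (1.0 equiv) to F4 in CH2Cl2 at 0 °C. The first acylation leaves the second oxygen as the poorly nucleophilic chlorostannyl ether F6, so acylation stops at the mono-ester. Aqueous work-up hydrolyses the O–Sn bond to give 11.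

**Further compounds**

F1 | step 3 | (S)-4-benzyl-3-{3-[4-(tert-butyldimethylsilyloxy)-3-methoxyphenyl]propanoyl}oxazolidin-2-one | COc1cc(CCC(=O)N2C(=O)OC[C@@H]2Cc2ccccc2)ccc1O[Si](C)(C)C(C)(C)C
F2 | step 3 | trichlorotitanium Z-enolate of F1 | Cl[Ti](Cl)(Cl)O/C(=C\Cc1ccc(O[Si](C)(C)C(C)(C)C)c(OC)c1)N1C(=O)OC[C@@H]1Cc1ccccc1
F3 | step 4 | S,S′-diethyl (2R,3R)-2,3-bis[4-(tert-butyldimethylsilyloxy)-3-methoxybenzyl]butanebis(thioate) | CCSC(=O)[C@H](Cc1ccc(O[Si](C)(C)C(C)(C)C)c(OC)c1)[C@@H](Cc1ccc(O[Si](C)(C)C(C)(C)C)c(OC)c1)C(=O)SCC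
F4 | step 5 | (5R,6R)-2,2-dibutyl-5,6-bis[4-(tert-butyldimethylsilyloxy)-3-methoxybenzyl]-1,3,2-dioxastannepane | CCCC[Sn]1(CCCC)OC[C@H](Cc2ccc(O[Si](C)(C)C(C)(C)C)c(OC)c2)[C@@H](Cc2ccc(O[Si](C)(C)C(C)(C)C)c(OC)c2)CO1
F5 | step 5 | (E)-3-[4-(tert-butyldimethylsilyloxy)-3-methoxyphenyl]acryloyl chloride | COc1cc(/C=C/C(Cl)=O)ccc1O[Si](C)(C)C(C)(C)C
F6 | step 5 | O-chlorodibutylstannyl ether of 11 | COc1cc(/C=C/C(=O)OC[C@H](Cc2ccc(O[Si](C)(C)C(C)(C)C)c(OC)c2)[C@H](CO[Sn](Cl)(CCCC)CCCC)Cc2ccc(O[Si](C)(C)C(C)(C)C)c(OC)c2)ccc1O[Si](C)(C)C(C)(C)C
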